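The cyclopentane is closed between C8 and C9 (prostaglandin numbering), two carbons that are both electrophilic in an open-chain precursor: C9 is an aldehyde carbon and C8 the β-carbon of a (Z)-enoate whose ester carbon is C6. SmI2 reverses the polarity of C9 and in one operation forms the ring, sets C8 and the C9 carbinol under control of C11 and C12 (from a syn-aldol) and, because O9 and the C7 arm emerge cis, delivers the cis-fused γ-lactone. The precursor is an acyclic 7-oxohept-2-enoate that already carries the ω-chain. The C11 and C15 carbinols are oxidised together at the end.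

Key step: step 9

Remark: positions are given in prostaglandin numbering (C1 = carboxyl carbon, C20 = terminal methyl); (R)-δ-decalactone 1 is assumed to be bought enantiopure, and since C15 ends as a ketone its configuration only keeps the intermediates single diastereomers.

Step 1
Reactants: 1 (R)-δ-decalactone
Product: 4 (R)-5-(tert-butyldimethylsilyloxy)decanoic acid, via potassium (R)-5-hydroxydecanoate 2 (not isolated), via bis-silylated hydroxy acid 3 (not isolated)
Conditions: KOH, MeOH/H2O, rt; evaporate; TBSCl, imidazole, DMF, rt; then AcOH/H2O/THF, rt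
Reagents that add atoms: KOH, [K+].[OH-]; tert-butyldimethylsilyl chloride, CC(C)(C)[Si](C)(C)Cl
Why: Lactone saponification, O-silylation of both oxygens and selective hydrolysis of the labile silyl ester should give the protected acid without touching C15, which cannot relactonise once capped.

Step 2
Reactants: 4 (R)-5-(tert-butyldimethylsilyloxy)decanoic acid; 5 (S)-4-benzyl-1,3-thiazolidine-2-thione
Product: 6 (S)-4-benzyl-3-[(R)-5-(tert-butyldimethylsilyloxy)decanoyl]-1,3-thiazolidine-2-thione
Conditions: EDC·HCl, DMAP (cat.), CH2Cl2, 0 °C → rt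
Reagents that add atoms: none
Why: Carbodiimide (Steglich-type) N-acylation of the acidic N–H of the auxiliary should give the activated imide needed for soft enolisation.

Step 3
Reactants: 6 (S)-4-benzyl-3-[(R)-5-(tert-butyldimethylsilyloxy)decanoyl]-1,3-thiazolidine-2-thione; 7 acrolein
Product: 9 (S)-4-benzyl-3-{(2S,3R)-2-[(R)-3-(tert-butyldimethylsilyloxy)octyl]-3-hydroxypent-4-enoyl}-1,3-thiazolidine-2-thione, via trichlorotitanium (Z)-enolate 8 (not isolated)
Conditions: TiCl4 (1.05 equiv), i-Pr2NEt (1.1 equiv), N-methyl-2-pyrrolidinone (1 equiv), CH2Cl2, 0 °C; then 7, −78 → 0 °C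
Reagents that add atoms: none
Why: In this titanium-enolate aldol of an N-acylthiazolidinethione (Crimmins aldol) the (Z)-enolate should react through a non-chelated closed chair on the face away from the benzyl group, giving the "Evans-syn" adduct that sets C12 and C11 in the syn relationship that becomes trans on the ring.

Step 4
Reactants: 9 aldol adduct
Product: 10 (S)-4-benzyl-3-{(2S,3R)-3-(tert-butyldimethylsilyloxy)-2-[(R)-3-(tert-butyldimethylsilyloxy)octyl]pent-4-enoyl}-1,3-thiazolidine-2-thione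
Conditions: TBSOTf, 2,6-lutidine, CH2Cl2, −78 °C
Reagents that add atoms: tert-butyldimethylsilyl triflate, CC(C)(C)[Si](C)(C)OS(=O)(=O)C(F)(F)F
Why: Silyl triflate O-silylation under non-nucleophilic base should cap the C11 carbinol without retro-aldol cleavage or loss of the auxiliary.

Step 5
Reactants: 10 silylated aldol adduct
Product: 11 (2S,3R)-3-(tert-butyldimethylsilyloxy)-2-[(R)-3-(tert-butyldimethylsilyloxy)octyl]pent-4-enal
Conditions: i-Bu2AlH (1.2 equiv), CH2Cl2, −78 °C; aq. potassium sodium tartrate (KNaC4H4O6)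
Reagents that add atoms: none
Why: Partial hydride reduction of the N-acylthiazolidinethione should stop at the tetrahedral aluminium adduct, which releases the aldehyde and auxiliary 5 only on work-up, so the α-centre C12 is not enolised.

Step 6
Reactants: 11 aldehyde; 12 methyl bis(2,2,2-trifluoroethyl)phosphonoacetate
Product: 13 methyl (2Z,4R,5R)-5-(tert-butyldimethylsilyloxy)-4-[(R)-3-(tert-butyldimethylsilyloxy)octyl]hepta-2,6-dienoate
Conditions: KN(SiMe3)2, 18-crown-6, THF, −78 °C
Reagents that add atoms: none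
Why: The Still–Gennari variant of the Horner–Wadsworth–Emmons olefination should give the (Z)-enoate kinetically, because the trifluoroethyl phosphonate adduct eliminates faster than it equilibrates, and at −78 °C C12 should survive.

Step 7
Reactants: 13 (Z)-dienoate
Product: 15 methyl (2Z,4R,5R)-5-(tert-butyldimethylsilyloxy)-7-hydroxy-4-[(R)-3-(tert-butyldimethylsilyloxy)octyl]hept-2-enoate, via B-alkyl-9-BBN adduct 14 (not isolated)
Conditions: 9-BBN, THF, 0 °C → rt; then NaBO3·4H2O, H2O, rt
Reagents that add atoms: sodium perborate tetrahydrate (NaBO3·4H2O), [Na+].[Na+].O[B-]1(O)OO[B-](O)(O)OO1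
Why: Anti-Markovnikov hydroboration–oxidation should be chemoselective, since 9-BBN adds to the monosubstituted C9=C10 alkene far faster than to the hindered, electron-poor enoate and perborate oxidises the C–B bond without harming ester or silyl ethers.

Step 8
Reactants: 15 primary alcohol
Product: 16 methyl (2Z,4R,5R)-5-(tert-butyldimethylsilyloxy)-7-oxo-4-[(R)-3-(tert-butyldimethylsilyloxy)octyl]hept-2-enoate
Conditions: Dess–Martin periodinane, pyridine, CH2Cl2, 0 °C → rt
Reagents that add atoms: none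
Why: Dess–Martin oxidation under buffered conditions should stop at the aldehyde and avoid both β-elimination of the C11 silyloxy group and Z/E isomerisation of the enoate.

Step 9
Reactants: 16 aldehyde (Z)-enoate
Product: 18 (3aR,4R,5R,6aS)-5-(tert-butyldimethylsilyloxy)-4-[(R)-3-(tert-butyldimethylsilyloxy)octyl]hexahydro-2H-cyclopenta[b]furan-2-one, via cis-hydroxy ester 17 (not isolated)
Conditions: SmI2 (2.5 equiv), MeOH (4 equiv), THF (0.01 M), −78 °C → rt
Reagents that add atoms: none
Why: SmI2 (divalent samarium) transfers one electron to the C9 aldehyde to give a trivalent-samarium ketyl, an umpoled C9 that adds to C8, the β-carbon of the (Z)-enoate, and the resulting C7 radical is reduced by a second SmI2 to the ester enolate and protonated by MeOH, so two electrophilic carbons are joined reductively. The closest known reaction type is the SmI2-mediated ketyl–olefin (aldehyde–enoate) cyclisation to 2-(2-hydroxycyclopentyl)acetates. The carbocycle C8–C9–C10–C11–C12 closes 5-exo-trig, and the lactone O9–C6–C7–C8–C9 then closes 5-exo-trig by acyl substitution of the samarium alkoxide on the methyl ester. C8 is set by the existing centres: in the chair-like transition state the C11 silyloxy group and the C12 chain are pseudo-equatorial, which places C7 trans to the C12 chain and cis to O11 (8R). C9 is set by the enoate geometry: the (Z)-ester can bind the samarium on the ketyl oxygen and hold O9 on the side of the C7 arm (9S), the syn sense known for (Z)-enoates, and only this cis γ-hydroxy ester can lactonise. The step needs ketyl formation and 5-exo closure to outrun pinacol coupling, enoate reduction and simple aldehyde reduction, which low temperature, high dilution and MeOH as the only proton source should secure; the C11 silyloxy group is γ to C9 and cannot be expelled.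

Step 10
Reactants: 18 lactone
Product: 19 (3aR,4R,5R,6aS)-5-(tert-butyldimethylsilyloxy)-4-[(R)-3-(tert-butyldimethylsilyloxy)octyl]hexahydro-2H-cyclopenta[b]furan-2-ol (both anomers)
Conditions: i-Bu2AlH (1.1 equiv), toluene, −78 °C
Reagents that add atoms: none
Why: Partial lactone reduction should stop at the lactol because the aluminium hemiacetal is stable at −78 °C.

Step 11
Reactants: 19 lactol; 20 (4-carboxybutyl)triphenylphosphonium bromide
Product: 21 (Z)-7-{(1R,2R,3R,5S)-3-(tert-butyldimethylsilyloxy)-2-[(R)-3-(tert-butyldimethylsilyloxy)octyl]-5-hydroxycyclopentyl}hept-5-enoic acid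
Conditions: KOt-Bu, THF, 0 °C → rt; NaH2PO4 work-up (pH 5)
Reagents that add atoms: none
Why: Wittig olefination of the open hydroxy-aldehyde form of the lactol with the unstabilised, lithium-free ylide should give the (Z)-C5=C6 alkene and free O9, the bulky C11 silyl ether being slow to migrate to the C9 alkoxide.

Step 12
Reactants: 21 hydroxy acid
Product: 23 (Z)-7-{(1R,2R,3R,5S)-3-hydroxy-2-[(R)-3-hydroxyoctyl]-5-[(4-methoxytetrahydro-2H-pyran-4-yl)oxy]cyclopentyl}hept-5-enoic acid, via 9-O-MTHP bis-silyl ether 22 (not isolated)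
Conditions: 4-methoxy-3,6-dihydro-2H-pyran, PPTS (cat.), CH2Cl2, 0 °C → rt; then Bu4NF, THF, rt
Reagents that add atoms: 4-methoxy-3,6-dihydro-2H-pyran, COC1=CCOCC1
Why: Acid-catalysed addition of the C9–OH to the enol ether (acetalisation) should give the achiral 4-methoxytetrahydropyran-4-yl (MTHP) ketal, which is stable to fluoride, so that Bu4NF then cleaves only the two silyl ethers while any ketal ester at the acid reverts on work-up.

Step 13
Reactants: 23 diol acid
Product: 24 (Z)-7-{(1R,2R,5S)-5-[(4-methoxytetrahydro-2H-pyran-4-yl)oxy]-3-oxo-2-(3-oxooctyl)cyclopentyl}hept-5-enoic acid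
Conditions: Dess–Martin periodinane, pyridine, CH2Cl2, 0 °C → rt
Reagents that add atoms: none
Why: Dess–Martin oxidation should convert both free secondary carbinols (C11 and C15) into ketones in one operation while O9 is masked, and C12, now α to the C11 ketone, keeps its thermodynamically favoured trans relationship to C8.

Step 14
Reactants: 24 ketal diketone acid
Product: 25 13,14-dihydro-15-keto-PGD2, (Z)-7-[(1R,2R,5S)-5-hydroxy-3-oxo-2-(3-oxooctyl)cyclopentyl]hept-5-enoic acid
Conditions: AcOH/H2O/THF (3:1:1), rt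
Reagents that add atoms: none
Why: Mild acid hydrolysis of the ketal (acetal cleavage) should free the C9–OH under conditions too weak to dehydrate the β-hydroxy ketone or to start aldol reactions of the 1,5-diketone.

Compound list
1 | (R)-δ-decalactone, (6R)-6-pentyltetrahydro-2H-pyran-2-one | CCCCC[C@@H]1CCCC(=O)O1 | starting material
2 | potassium (R)-5-hydroxydecanoate | CCCCC[C@@H](O)CCCC(=O)[O-].[K+] | intermediate
3 | tert-butyldimethylsilyl (R)-5-(tert-butyldimethylsilyloxy)decanoate | CCCCC[C@@H](O[Si](C)(C)C(C)(C)C)CCCC(=O)O[Si](C)(C)C(C)(C)C | intermediate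
4 | (R)-5-(tert-butyldimethylsilyloxy)decanoic acid | CCCCC[C@@H](O[Si](C)(C)C(C)(C)C)CCCC(=O)O | intermediate
5 | (S)-4-benzyl-1,3-thiazolidine-2-thione | S=C1N[C@@H](Cc2ccccc2)CS1 | starting material
6 | (S)-4-benzyl-3-[(R)-5-(tert-butyldimethylsilyloxy)decanoyl]-1,3-thiazolidine-2-thione | CCCCC[C@@H](O[Si](C)(C)C(C)(C)C)CCCC(=O)N1[C@@H](Cc2ccccc2)CSC1=S | intermediate
7 | acrolein | C=CC=O | starting material
8 | trichlorotitanium (Z)-enolate of 6 | CCCCC[C@@H](O[Si](C)(C)C(C)(C)C)CC/C=C(\O[Ti](Cl)(Cl)Cl)N1[C@@H](Cc2ccccc2)CSC1=S | intermediate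
9 | (S)-4-benzyl-3-{(2S,3R)-2-[(R)-3-(tert-butyldimethylsilyloxy)octyl]-3-hydroxypent-4-enoyl}-1,3-thiazolidine-2-thione | CCCCC[C@@H](O[Si](C)(C)C(C)(C)C)CC[C@H](C(=O)N1[C@@H](Cc2ccccc2)CSC1=S)[C@H](O)C=C | intermediate
10 | (S)-4-benzyl-3-{(2S,3R)-3-(tert-butyldimethylsilyloxy)-2-[(R)-3-(tert-butyldimethylsilyloxy)octyl]pent-4-enoyl}-1,3-thiazolidine-2-thione | CCCCC[C@@H](O[Si](C)(C)C(C)(C)C)CC[C@H](C(=O)N1[C@@H](Cc2ccccc2)CSC1=S)[C@H](O[Si](C)(C)C(C)(C)C)C=C | intermediate
11 | (2S,3R)-3-(tert-butyldimethylsilyloxy)-2-[(R)-3-(tert-butyldimethylsilyloxy)octyl]pent-4-enal | CCCCC[C@@H](O[Si](C)(C)C(C)(C)C)CC[C@H](C=O)[C@H](O[Si](C)(C)C(C)(C)C)C=C | intermediate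
12 | methyl bis(2,2,2-trifluoroethyl)phosphonoacetate | COC(=O)CP(=O)(OCC(F)(F)F)OCC(F)(F)F | starting material
13 | methyl (2Z,4R,5R)-5-(tert-butyldimethylsilyloxy)-4-[(R)-3-(tert-butyldimethylsilyloxy)octyl]hepta-2,6-dienoate | CCCCC[C@@H](O[Si](C)(C)C(C)(C)C)CC[C@H](/C=C\C(=O)OC)[C@H](O[Si](C)(C)C(C)(C)C)C=C | intermediate
14 | B-alkyl-9-borabicyclo[3.3.1]nonane adduct of 13 at C9 | CCCCC[C@@H](O[Si](C)(C)C(C)(C)C)CC[C@H](/C=C\C(=O)OC)[C@H](O[Si](C)(C)C(C)(C)C)CCB1C2CCCC1CCC2 | intermediate
15 | methyl (2Z,4R,5R)-5-(tert-butyldimethylsilyloxy)-7-hydroxy-4-[(R)-3-(tert-butyldimethylsilyloxy)octyl]hept-2-enoate | CCCCC[C@@H](O[Si](C)(C)C(C)(C)C)CC[C@H](/C=C\C(=O)OC)[C@H](O[Si](C)(C)C(C)(C)C)CCO | intermediate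
16 | methyl (2Z,4R,5R)-5-(tert-butyldimethylsilyloxy)-7-oxo-4-[(R)-3-(tert-butyldimethylsilyloxy)octyl]hept-2-enoate | CCCCC[C@@H](O[Si](C)(C)C(C)(C)C)CC[C@H](/C=C\C(=O)OC)[C@H](O[Si](C)(C)C(C)(C)C)CC=O | intermediate
17 | methyl 2-{(1R,2R,3R,5S)-3-(tert-butyldimethylsilyloxy)-2-[(R)-3-(tert-butyldimethylsilyloxy)octyl]-5-hydroxycyclopentyl}acetate | CCCCC[C@@H](O[Si](C)(C)C(C)(C)C)CC[C@H]1[C@H](O[Si](C)(C)C(C)(C)C)C[C@H](O)[C@@H]1CC(=O)OC | intermediate
18 | (3aR,4R,5R,6aS)-5-(tert-butyldimethylsilyloxy)-4-[(R)-3-(tert-butyldimethylsilyloxy)octyl]hexahydro-2H-cyclopenta[b]furan-2-one | CCCCC[C@@H](O[Si](C)(C)C(C)(C)C)CC[C@H]1[C@H](O[Si](C)(C)C(C)(C)C)C[C@@H]2OC(=O)C[C@H]12 | intermediate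
19 | (3aR,4R,5R,6aS)-5-(tert-butyldimethylsilyloxy)-4-[(R)-3-(tert-butyldimethylsilyloxy)octyl]hexahydro-2H-cyclopenta[b]furan-2-ol (both anomers) | CCCCC[C@@H](O[Si](C)(C)C(C)(C)C)CC[C@H]1[C@H](O[Si](C)(C)C(C)(C)C)C[C@@H]2OC(O)C[C@H]12 | intermediate
20 | (4-carboxybutyl)triphenylphosphonium bromide | OC(=O)CCCC[P+](c1ccccc1)(c1ccccc1)c1ccccc1.[Br-] | starting material
21 | (Z)-7-{(1R,2R,3R,5S)-3-(tert-butyldimethylsilyloxy)-2-[(R)-3-(tert-butyldimethylsilyloxy)octyl]-5-hydroxycyclopentyl}hept-5-enoic acid | CCCCC[C@@H](O[Si](C)(C)C(C)(C)C)CC[C@H]1[C@H](O[Si](C)(C)C(C)(C)C)C[C@H](O)[C@@H]1C/C=C\CCCC(=O)O | intermediate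
22 | (Z)-7-{(1R,2R,3R,5S)-3-(tert-butyldimethylsilyloxy)-2-[(R)-3-(tert-butyldimethylsilyloxy)octyl]-5-[(4-methoxytetrahydro-2H-pyran-4-yl)oxy]cyclopentyl}hept-5-enoic acid | CCCCC[C@@H](O[Si](C)(C)C(C)(C)C)CC[C@H]1[C@H](O[Si](C)(C)C(C)(C)C)C[C@H](OC2(OC)CCOCC2)[C@@H]1C/C=C\CCCC(=O)O | intermediate
23 | (Z)-7-{(1R,2R,3R,5S)-3-hydroxy-2-[(R)-3-hydroxyoctyl]-5-[(4-methoxytetrahydro-2H-pyran-4-yl)oxy]cyclopentyl}hept-5-enoic acid | CCCCC[C@@H](O)CC[C@H]1[C@H](O)C[C@H](OC2(OC)CCOCC2)[C@@H]1C/C=C\CCCC(=O)O | intermediate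
24 | (Z)-7-{(1R,2R,5S)-5-[(4-methoxytetrahydro-2H-pyran-4-yl)oxy]-3-oxo-2-(3-oxooctyl)cyclopentyl}hept-5-enoic acid | CCCCCC(=O)CC[C@H]1C(=O)C[C@H](OC2(OC)CCOCC2)[C@@H]1C/C=C\CCCC(=O)O | intermediate
25 | 13,14-dihydro-15-keto-PGD2, (Z)-7-[(1R,2R,5S)-5-hydroxy-3-oxo-2-(3-oxooctyl)cyclopentyl]hept-5-enoic acid | CCCCCC(=O)CC[C@H]1C(=O)C[C@H](O)[C@@H]1C/C=C\CCCC(=O)O | target

Total step count: 14. Longest linear sequence: 14 steps (1 → 25).

Steps most likely to fail

Step 9 (key step). The facial sense at C9 may be lost: if dipole repulsion outweighs binding of the ester to samarium, the ketyl oxygen adds anti to the C7 arm and lactonisation cannot follow. C8 should stay secure because C11 and C12 reinforce each other. The fallback sets out from 16, accepts the anti cyclisation and corrects C9 by inversion. The expected product is then methyl 2-{(1R,2R,3R,5R)-3-(tert-butyldimethylsilyloxy)-2-[(R)-3-(tert-butyldimethylsilyloxy)octyl]-5-hydroxycyclopentyl}acetate F1. Saponification (LiOH, THF/H2O, rt) gives the corresponding 9β-hydroxy acid F2. Mitsunobu lactonisation (PPh3, DIAD, THF, 0 °C) displaces the activated C9 oxygen by the carboxylate with inversion, gives the cis-fused lactone and comes back to the route at 18.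

Step 7. Chemoselectivity may fail in two ways: the borane may attack the enoate, or the new C9 alkoxide may add to C8 (6-exo oxa-Michael) during the basic oxidative work-up. The fallback sets out from 13 and oxidises the vinyl group directly with a nitrite-modified, aldehyde-selective Wacker oxidation (PdCl2(PhCN)2, CuCl2·2H2O and AgNO2, all catalytic, O2, t-BuOH/MeNO2, rt). The allylic silyloxy group should steer oxygen to the terminal carbon, so no free alcohol is ever present. It comes back to the route at 16, skips 15 and makes no new compound (F0).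

Step 6. Kinetic Z-selectivity may erode, and the base may epimerise C12 by enolising aldehyde 11. The fallback sets out from 11 and takes the Z-geometry from an alkyne. Corey–Fuchs homologation under neutral conditions (CBr4, PPh3, CH2Cl2, 0 °C) gives (3R,4R,7R)-4-(2,2-dibromoethenyl)-3,7-bis(tert-butyldimethylsilyloxy)dodec-1-ene F3. Treatment with n-BuLi (2 equiv, THF, −78 °C) and then ClCO2Me gives methyl (4R,5R)-5-(tert-butyldimethylsilyloxy)-4-[(R)-3-(tert-butyldimethylsilyloxy)octyl]hept-6-en-2-ynoate F4. Semi-hydrogenation (H2, one equivalent, Pd/CaCO3 poisoned with Pb(OAc)2, quinoline, EtOAc) sets the (Z)-enoate by syn addition and comes back to the route at 13.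

Further compounds
F1 | step 9 | methyl 2-{(1R,2R,3R,5R)-3-(tert-butyldimethylsilyloxy)-2-[(R)-3-(tert-butyldimethylsilyloxy)octyl]-5-hydroxycyclopentyl}acetate | CCCCC[C@@H](O[Si](C)(C)C(C)(C)C)CC[C@H]1[C@H](O[Si](C)(C)C(C)(C)C)C[C@@H](O)[C@@H]1CC(=O)OC
F2 | step 9 | 2-{(1R,2R,3R,5R)-3-(tert-butyldimethylsilyloxy)-2-[(R)-3-(tert-butyldimethylsilyloxy)octyl]-5-hydroxycyclopentyl}acetic acid | CCCCC[C@@H](O[Si](C)(C)C(C)(C)C)CC[C@H]1[C@H](O[Si](C)(C)C(C)(C)C)C[C@@H](O)[C@@H]1CC(=O)O
F0 | step 7 | none | none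
F3 | step 6 | (3R,4R,7R)-4-(2,2-dibromoethenyl)-3,7-bis(tert-butyldimethylsilyloxy)dodec-1-ene | CCCCC[C@@H](O[Si](C)(C)C(C)(C)C)CC[C@H](C=C(Br)Br)[C@H](O[Si](C)(C)C(C)(C)C)C=C
F4 | step 6 | methyl (4R,5R)-5-(tert-butyldimethylsilyloxy)-4-[(R)-3-(tert-butyldimethylsilyloxy)octyl]hept-6-en-2-ynoate | CCCCC[C@@H](O[Si](C)(C)C(C)(C)C)CC[C@H](C#CC(=O)OC)[C@H](O[Si](C)(C)C(C)(C)C)C=C
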